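**Retrosynthetic overview**
1. The C-10 methyl carbinol is made last, by equatorial methyl addition to a C-10 ketone.
2. All three rings come from one acyclic triepoxide in a single Lewis-acid operation. The 2,3-/6,7-diepoxide with a silyl enol ether terminator gives the oxepane first, then its fused cyclohexanone. The cis-18,19-epoxide with the C-14=C-15 olefin closes ring A independently in the same flask.
3. The acyclic precursor is joined at C-14=C-15 by cross-metathesis of a C15 left half and a C14 right half, each already carrying its Shi epoxide(s).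
4. The left half comes from geranyl bromide (amide alkylation, Shi epoxidation, vinyl ketone, conjugate allylation that fixes the enol ether regiochemistry).
5. The right half comes from neryl acetate (hydroxyselenation–elimination, methallyl coupling, Shi epoxidation); its (Z)-olefin is what places 18-OH cis to the side chain.

Assumption: positions are quoted with squalene-type locants C-1 to C-24 along the acyclic chain (C-3 and C-18 secondary carbinols, C-10 methyl carbinol, C-14=C-15 ring A olefin), and both Shi epoxidations use the commercial D-fructose-derived ketone.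

**Step 1**
Reactants: 1 geranyl bromide; 2 N-methoxy-N-methylacetamide
Product: 4 (4E)-N-methoxy-N,5,9-trimethyldeca-4,8-dienamide, via lithium enolate 3 (not isolated)
Conditions: LiN(iPr)2, THF, −78 °C; then 1, −78 → −20 °C
Reagents that add atoms: none
Why: Enolate alkylation (SN2) of the Weinreb acetamide enolate with the primary allylic bromide leaves both trisubstituted olefins and the (E)-geometry untouched.

**Step 2**
Reactants: 4 (4E)-N-methoxy-N,5,9-trimethyldeca-4,8-dienamide
Product: 5 (4R,5R,8R)-4,5:8,9-diepoxy-N-methoxy-N,5,9-trimethyldecanamide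
Conditions: D-fructose-derived Shi ketone (2 × 30 mol %), 2KHSO5·KHSO4·K2SO4, K2CO3, Bu4NHSO4, MeCN–(MeO)2CH2–aq. Na2B4O7 buffer (pH 10.5), 0 °C
Reagents that add atoms: potassium peroxymonosulfate ([K+].OOS(=O)(=O)[O-])
Why: Shi asymmetric epoxidation; the chiral dioxirane epoxidises both electron-rich trisubstituted olefins through the spiro transition state, giving (R) at each CH carbon (C-3, C-7) and (R) at C-6, while the amide is inert.

**Step 3**
Reactants: 5 (4R,5R,8R)-4,5:8,9-diepoxy-N-methoxy-N,5,9-trimethyldecanamide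
Product: 6 (6R,7R,10R)-6,7:10,11-diepoxy-7,11-dimethyldodec-1-en-3-one
Conditions: CH2=CHMgBr, THF, −78 → 0 °C; inverse quench into cold aq. NaHSO4
Reagents that add atoms: vinylmagnesium bromide (C=C[Mg]Br)
Why: Weinreb ketone synthesis; the chelated tetrahedral adduct prevents over-addition and collapses to the vinyl ketone on acidic quench, and trisubstituted epoxides survive the Grignard reagent at low temperature.

**Step 4**
Reactants: 6 (6R,7R,10R)-6,7:10,11-diepoxy-7,11-dimethyldodec-1-en-3-one
Product: 7 trimethyl{[(5Z,9R,10R,13R)-9,10:13,14-diepoxy-10,14-dimethylpentadeca-1,5-dien-6-yl]oxy}silane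
Conditions: CH2=CHCH2MgBr, CuBr·SMe2, Me3SiCl, THF, −78 °C; Et3N, aq. NaHCO3; filtration through Et3N-deactivated silica
Reagents that add atoms: allylmagnesium bromide (C=CC[Mg]Br); chlorotrimethylsilane (C[Si](C)(C)Cl)
Why: Me3SiCl-accelerated organocopper conjugate addition to the s-cis vinyl ketone forms C-12–C-13 and traps the enolate regiospecifically as the (Z)-silyl enol ether towards C-11, which deprotonation of the ketone could not do.

**Step 5**
Reactants: 8 neryl acetate [(2Z)-3,7-dimethylocta-2,6-dien-1-yl acetate]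
Product: 11 (2Z,5E)-7-hydroxy-3,7-dimethylocta-2,5-dien-1-yl acetate, via hydroxy selenide 9 (not isolated), via selenoxide 10 (not isolated)
Conditions: N-(phenylselanyl)phthalimide, H2O, camphorsulfonic acid (cat.), CH2Cl2, 23 °C; then 30% H2O2, pyridine (cat.), THF, 0 → 23 °C
Reagents that add atoms: water (O)
Why: Hydroxyselenation then selenoxide syn-elimination; selenium attacks only the electron-rich 6,7-olefin (the 2,3-olefin is deactivated by the allylic acetate), water opens the seleniranium ion at the tertiary carbon, and elimination can only go towards C-5, giving the (E)-allylic tertiary alcohol.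

**Step 6**
Reactants: 11 (2Z,5E)-7-hydroxy-3,7-dimethylocta-2,5-dien-1-yl acetate
Product: 12 (5Z,8E)-2,6,10-trimethylundeca-1,5,8-trien-10-ol
Conditions: CH2=C(Me)CH2MgCl (3 equiv), Li2CuCl4 (5 mol %), THF, −78 → 0 °C
Reagents that add atoms: 2-methylallylmagnesium chloride (CC(=C)C[Mg]Cl)
Why: Copper-catalysed Grignard allylic substitution at the primary carbon of the γ,γ-disubstituted allylic acetate (SN2, (Z)-olefin retained); the first equivalent of Grignard reagent only deprotonates the tertiary alcohol.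

**Step 7**
Reactants: 12 (5Z,8E)-2,6,10-trimethylundeca-1,5,8-trien-10-ol
Product: 13 (5R,6S,8E)-5,6-epoxy-2,6,10-trimethylundeca-1,8-dien-10-ol
Conditions: D-fructose-derived Shi ketone (30 mol %), 2KHSO5·KHSO4·K2SO4 (1.1 equiv KHSO5), K2CO3, Bu4NHSO4, MeCN–(MeO)2CH2–aq. Na2B4O7 buffer, −10 °C, stopped at about 90% conversion
Reagents that add atoms: potassium peroxymonosulfate ([K+].OOS(=O)(=O)[O-])
Why: Shi asymmetric epoxidation; the trisubstituted (Z)-olefin reacts faster than the 1,1-disubstituted and the hindered trans-disubstituted olefins, and the same spiro transition state places (R) at the CH carbon C-18, hence the cis-(18R,19S)-epoxide.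

**Step 8**
Reactants: 7 trimethyl{[(5Z,9R,10R,13R)-9,10:13,14-diepoxy-10,14-dimethylpentadeca-1,5-dien-6-yl]oxy}silane; 13 (5R,6S,8E)-5,6-epoxy-2,6,10-trimethylundeca-1,8-dien-10-ol (3 equiv, excess recovered)
Product: 14 (3R,6R,7R,10Z,14E,18R,19S,21E)-2,3:6,7:18,19-triepoxy-2,6,15,19,23-pentamethyl-10-[(trimethylsilyl)oxy]tetracosa-10,14,21-trien-23-ol (14E/14Z mixture; E shown)
Conditions: second-generation Hoveyda–Grubbs catalyst [(H2IMes)Cl2Ru=CH(o-iPrOC6H4)] (10 mol %), CH2Cl2, 40 °C; Et3N-deactivated silica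
Reagents that add atoms: none
Why: Olefin cross-metathesis of the terminal olefin of 7 with the 1,1-disubstituted olefin of 13 builds the trisubstituted C-14=C-15 bond with loss of ethene; its geometry sets no stereocentre, and the epoxides, tertiary alcohol and fully substituted silyl enol ether are spectators.

**Step 9**
Reactants: 14 (3R,6R,7R,10Z,14E,18R,19S,21E)-2,3:6,7:18,19-triepoxy-2,6,15,19,23-pentamethyl-10-[(trimethylsilyl)oxy]tetracosa-10,14,21-trien-23-ol
Product: 16 (3R,5aR,6R,9aR)-3-hydroxy-6-(2-{(5R,6S)-5-hydroxy-6-[(2E)-4-hydroxy-4-methylpent-2-en-1-yl]-2,6-dimethylcyclohex-1-en-1-yl}ethyl)-2,2,5a-trimethyloctahydro-1-benzoxepin-7(2H)-one, via tris(trimethylsilyl) ether 15 (not isolated)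
Conditions: Me3SiOTf (3 equiv), 2,6-di-tert-butyl-4-methylpyridine (4 equiv), CH2Cl2 (0.005 M), −78 °C; then K2CO3, MeOH, 0 → 23 °C
Reagents that add atoms: none
Why: Proposed new method: silylation of the 2,3-epoxide triggers 7-endo attack by the 6,7-epoxide oxygen, and the resulting epoxonium ion is opened at C-6 with inversion by the silyl enol ether through a chair (trans-fused benzoxepinone, C-3 and C-7 retained, C-12 equatorial); independently the silylated cis-epoxide is opened at C-19 with inversion by the C-14=C-15 olefin (C-18 retained, 18-O cis to the C-20 chain, either olefin geometry converging) and the C-15 cation loses H-14 to the tetrasubstituted olefin; the closest known reaction types are silyl-triflate-promoted tandem oxa-/carbacyclisation of diepoxy enol silanes and Lewis-acid epoxy-olefin monocyclisation, and the K2CO3/MeOH work-up removes the silyl ethers and equilibrates C-11 to the equatorial epimer.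

**Step 10**
Reactants: 16 (3R,5aR,6R,9aR)-3-hydroxy-6-(2-{(5R,6S)-5-hydroxy-6-[(2E)-4-hydroxy-4-methylpent-2-en-1-yl]-2,6-dimethylcyclohex-1-en-1-yl}ethyl)-2,2,5a-trimethyloctahydro-1-benzoxepin-7(2H)-one
Product: 17 target
Conditions: MeLi (8 equiv), CeCl3 (8 equiv), THF, −78 → 0 °C; aq. NH4Cl
Reagents that add atoms: methyllithium ([Li]C)
Why: Organocerium 1,2-addition (non-basic, so no enolisation) attacks the cyclohexanone from the equatorial direction because the axial face is blocked by the syn-axial C-6 methyl, giving the axial C-10 hydroxyl (10S); the three free hydroxyls only consume reagent.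

**Compound list**
1 | geranyl bromide, (2E)-1-bromo-3,7-dimethylocta-2,6-diene | CC(C)=CCC/C(C)=C/CBr | starting material
2 | N-methoxy-N-methylacetamide | CC(=O)N(C)OC | starting material
3 | lithium enolate of 2 | C=C(O[Li])N(C)OC | intermediate (not isolated)
4 | (4E)-N-methoxy-N,5,9-trimethyldeca-4,8-dienamide | CC(C)=CCC/C(C)=C/CCC(=O)N(C)OC | intermediate
5 | (4R,5R,8R)-4,5:8,9-diepoxy-N-methoxy-N,5,9-trimethyldecanamide | CC1(C)O[C@@H]1CC[C@@]2(C)O[C@@H]2CCC(=O)N(C)OC | intermediate
6 | (6R,7R,10R)-6,7:10,11-diepoxy-7,11-dimethyldodec-1-en-3-one | CC1(C)O[C@@H]1CC[C@@]2(C)O[C@@H]2CCC(=O)C=C | intermediate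
7 | trimethyl{[(5Z,9R,10R,13R)-9,10:13,14-diepoxy-10,14-dimethylpentadeca-1,5-dien-6-yl]oxy}silane | CC1(C)O[C@@H]1CC[C@@]2(C)O[C@@H]2CC/C(O[Si](C)(C)C)=C/CCC=C | intermediate
8 | neryl acetate, (2Z)-3,7-dimethylocta-2,6-dien-1-yl acetate | CC(C)=CCC/C(C)=C\COC(C)=O | starting material
9 | hydroxy selenide, (2Z)-7-hydroxy-3,7-dimethyl-6-(phenylselanyl)oct-2-en-1-yl acetate (racemic at C-6) | CC(C)(O)C([Se]c1ccccc1)CC/C(C)=C\COC(C)=O | intermediate (not isolated)
10 | selenoxide, (2Z)-7-hydroxy-3,7-dimethyl-6-(phenylseleninyl)oct-2-en-1-yl acetate | CC(C)(O)C([Se](=O)c1ccccc1)CC/C(C)=C\COC(C)=O | intermediate (not isolated)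
11 | (2Z,5E)-7-hydroxy-3,7-dimethylocta-2,5-dien-1-yl acetate | CC(C)(O)/C=C/C/C(C)=C\COC(C)=O | intermediate
12 | (5Z,8E)-2,6,10-trimethylundeca-1,5,8-trien-10-ol | C=C(C)CC/C=C(C)\C/C=C/C(C)(C)O | intermediate
13 | (5R,6S,8E)-5,6-epoxy-2,6,10-trimethylundeca-1,8-dien-10-ol | C=C(C)CC[C@H]1O[C@@]1(C)C/C=C/C(C)(C)O | intermediate
14 | (3R,6R,7R,10Z,14E,18R,19S,21E)-2,3:6,7:18,19-triepoxy-2,6,15,19,23-pentamethyl-10-[(trimethylsilyl)oxy]tetracosa-10,14,21-trien-23-ol (14E/14Z mixture, E shown) | CC1(C)O[C@@H]1CC[C@@]2(C)O[C@@H]2CC/C(O[Si](C)(C)C)=C/CC/C=C(\C)CC[C@H]3O[C@@]3(C)C/C=C/C(C)(C)O | intermediate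
15 | tris(trimethylsilyl) ether of 16 (3-O, ring A 5-O and side-chain 4-O silylated) | CC1=C(CC[C@@H]2[C@@]3(C)CC[C@@H](O[Si](C)(C)C)C(C)(C)O[C@@H]3CCC2=O)[C@](C)(C/C=C/C(C)(C)O[Si](C)(C)C)[C@H](O[Si](C)(C)C)CC1 | intermediate (not isolated)
16 | (3R,5aR,6R,9aR)-3-hydroxy-6-(2-{(5R,6S)-5-hydroxy-6-[(2E)-4-hydroxy-4-methylpent-2-en-1-yl]-2,6-dimethylcyclohex-1-en-1-yl}ethyl)-2,2,5a-trimethyloctahydro-1-benzoxepin-7(2H)-one | CC1=C(CC[C@@H]2[C@@]3(C)CC[C@@H](O)C(C)(C)O[C@@H]3CCC2=O)[C@](C)(C/C=C/C(C)(C)O)[C@H](O)CC1 | intermediate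
17 | (3R,5aR,6R,7S,9aR)-6-(2-{(5R,6S)-5-hydroxy-6-[(2E)-4-hydroxy-4-methylpent-2-en-1-yl]-2,6-dimethylcyclohex-1-en-1-yl}ethyl)-2,2,5a,7-tetramethyldecahydro-1-benzoxepine-3,7-diol | CC1=C(CC[C@@H]2[C@@]3(C)CC[C@@H](O)C(C)(C)O[C@@H]3CC[C@]2(C)O)[C@](C)(C/C=C/C(C)(C)O)[C@H](O)CC1 | target

**Totals**
Total step count: 10. Longest linear sequence: 7 steps (steps 1–4, 8, 9, 10 from geranyl bromide); the right half adds a 3-step branch (steps 5–7).

**Three steps most likely to fail**

1. The double cascade (step 9). This is the weakest step, and the olefin regiochemistry in ring A is its main uncertainty. The tetrasubstituted olefin is the Zaitsev and thermodynamic outcome, but H-14 sits next to quaternary C-19. Proton loss from C-16 or the C-15 methyl (giving the 15,16- or exocyclic olefin) is probably the kinetically preferred pathway, so the desired isomer may well be the minor one. Capture of the C-15 cation by O-18 (a 15,18-bridged ether) can also compete. Later equilibration with acid is not an option because of the tertiary allylic alcohol. In addition, two cascades must run cleanly in one molecule. Fallback (sets out from 7, uses 13, returns at 16): run the two ring-forming events one after the other. Treat 7 alone with Me3SiOTf and 2,6-di-tert-butyl-4-methylpyridine at −78 °C, then K2CO3/MeOH, to obtain the bicyclic hydroxy ketone (3R,5aR,6R,9aR)-6-(but-3-en-1-yl)-3-hydroxy-2,2,5a-trimethyloctahydro-1-benzoxepin-7(2H)-one F1. Cross-metathesise F1 with 13 (no silyl enol ether present any more) to the epoxy ketone F2. Then close ring A on F2 on its own with Me3SiOTf and the hindered pyridine followed by K2CO3/MeOH. Promoter, base and temperature for the proton loss can then be screened without endangering the oxepane cascade, and olefin isomers are separated at 16. This does not by itself solve the regiochemistry.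

2. The cross-metathesis (step 8). Forming a trisubstituted olefin from a 1,1-disubstituted partner is slow, and the trimethylsilyl enol ether has to survive catalyst and purification. Fallback (sets out from 13, uses 6, returns at 16): make the C-14=C-15 bond by a Wittig reaction and use metathesis only for an easy enone coupling.
- Ozonise the 1,1-disubstituted olefin of 13 selectively (O3, pyridine, CH2Cl2, −78 °C; Me2S) to the methyl ketone (5R,6S,8E)-5,6-epoxy-10-hydroxy-6,10-dimethylundec-8-en-2-one F3.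
- Olefinate with Ph3P=CHCH2CH=CH2 (from the phosphonium bromide and NaN(SiMe3)2) to the skipped diene (4E,8R,9S,11E)-8,9-epoxy-5,9,13-trimethyltetradeca-1,4,11-trien-13-ol F4 (geometry at C-4 again irrelevant).
- Cross-metathesise the terminal olefin of F4 with vinyl ketone 6 (second-generation Hoveyda–Grubbs catalyst) to the enone (3R,6R,7R,11E,14E,18R,19S,21E)-2,3:6,7:18,19-triepoxy-23-hydroxy-2,6,15,19,23-pentamethyltetracosa-11,14,21-trien-10-one F5.
- Fix the enol ether regiochemistry by 1,4-hydrosilylation (Et3SiH, Pt2[(CH2=CHSiMe2)2O]3, zerovalent platinum) to the (Z)-triethylsilyl enol ether F6, the triethylsilyl analogue of 14.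
- Submit F6 to the step 9 conditions with a Bu4NF work-up to reach 16.

3. The Shi epoxidation of 12 (step 7). The (Z)-trisubstituted olefin may give lower enantioselectivity than (E)-olefins, and the 1,1-disubstituted and trans-disubstituted olefins can be over-oxidised. Fallback (sets out from 11, returns at 13): use the allylic alcohol as the directing group.
- Methanolyse 11 (K2CO3, MeOH) to the diol (2Z,5E)-3,7-dimethylocta-2,5-diene-1,7-diol F7.
- Carry out a Sharpless asymmetric epoxidation (Ti(OiPr)4, D-(−)-diethyl tartrate, t-BuOOH, 4 Å sieves, −20 °C), which touches only the allylic olefin and gives the epoxy diol (2R,3S,5E)-2,3-epoxy-3,7-dimethyloct-5-ene-1,7-diol F8.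
- Tosylate the primary hydroxyl selectively (TsCl, Et3N, DMAP) to the epoxy tosylate (2R,3S,5E)-2,3-epoxy-7-hydroxy-3,7-dimethyloct-5-en-1-yl 4-methylbenzenesulfonate F9.
- Displace the tosylate with CH2=C(Me)CH2MgCl and catalytic CuI at −40 °C to give 13.

**Further compounds**
F1 | step 9 | (3R,5aR,6R,9aR)-6-(but-3-en-1-yl)-3-hydroxy-2,2,5a-trimethyloctahydro-1-benzoxepin-7(2H)-one | C=CCC[C@@H]1[C@@]2(C)CC[C@@H](O)C(C)(C)O[C@@H]2CCC1=O
F2 | step 9 | (3R,5aR,6R,9aR)-3-hydroxy-6-[(3E)-6-{(2R,3S)-3-[(2E)-4-hydroxy-4-methylpent-2-en-1-yl]-3-methyloxiran-2-yl}-4-methylhex-3-en-1-yl]-2,2,5a-trimethyloctahydro-1-benzoxepin-7(2H)-one | CC(C)(O)/C=C/C[C@]1(C)O[C@@H]1CC/C(C)=C/CC[C@@H]2[C@@]3(C)CC[C@@H](O)C(C)(C)O[C@@H]3CCC2=O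
F3 | step 8 | (5R,6S,8E)-5,6-epoxy-10-hydroxy-6,10-dimethylundec-8-en-2-one | CC(=O)CC[C@H]1O[C@@]1(C)C/C=C/C(C)(C)O
F4 | step 8 | (4E,8R,9S,11E)-8,9-epoxy-5,9,13-trimethyltetradeca-1,4,11-trien-13-ol | C=CC/C=C(\C)CC[C@H]1O[C@@]1(C)C/C=C/C(C)(C)O
F5 | step 8 | (3R,6R,7R,11E,14E,18R,19S,21E)-2,3:6,7:18,19-triepoxy-23-hydroxy-2,6,15,19,23-pentamethyltetracosa-11,14,21-trien-10-one | CC1(C)O[C@@H]1CC[C@@]2(C)O[C@@H]2CCC(=O)/C=C/C/C=C(\C)CC[C@H]3O[C@@]3(C)C/C=C/C(C)(C)O
F6 | step 8 | (3R,6R,7R,10Z,14E,18R,19S,21E)-2,3:6,7:18,19-triepoxy-2,6,15,19,23-pentamethyl-10-[(triethylsilyl)oxy]tetracosa-10,14,21-trien-23-ol | CC1(C)O[C@@H]1CC[C@@]2(C)O[C@@H]2CC/C(O[Si](CC)(CC)CC)=C/CC/C=C(\C)CC[C@H]3O[C@@]3(C)C/C=C/C(C)(C)O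
F7 | step 7 | (2Z,5E)-3,7-dimethylocta-2,5-diene-1,7-diol | CC(C)(O)/C=C/C/C(C)=C\CO
F8 | step 7 | (2R,3S,5E)-2,3-epoxy-3,7-dimethyloct-5-ene-1,7-diol | CC(C)(O)/C=C/C[C@]1(C)O[C@@H]1CO
F9 | step 7 | (2R,3S,5E)-2,3-epoxy-7-hydroxy-3,7-dimethyloct-5-en-1-yl 4-methylbenzenesulfonate | CC(C)(O)/C=C/C[C@]1(C)O[C@@H]1COS(=O)(=O)c1ccc(C)cc1
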